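**Strategy**

- Retrosynthetic cuts, in order: the C2'–NH2 bond of the pyrimidine (ammonia on a sulfone that comes from a methyl thioether), the indole C3–C3a bond, the bond from the indole nitrogen to C2, the C2–C3 bond, and last an aryl C–I bond.
- Enabling feature: indole C3 is bonded to pyrimidine C4', so the indole nitrogen, C2, C3, C4' and the ring nitrogen next to C4' form a vinylogous amidine. C2 and C3 can therefore be grown from the acidic 4-methyl group of a pyrimidine as a stable N-aryl enamine whose β-carbon (the future C3) is nucleophilic, while C3a lies ortho to nitrogen on the benzo ring and can carry iodine.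
- Forward order: both six-membered rings are commercial. The aniline is iodinated ortho to nitrogen, the methylpyrimidine is extended by one carbon with an amide acetal, and the two halves are joined at nitrogen by enamine exchange.
- The pyrrole ring is the only ring made; it is closed at C3–C3a by palladium-catalysed enamine arylation, which delivers the full skeleton with both bromines in place. Oxidation at sulfur and exchange for NH2 finish the route.
- Stereochemistry: the target has no stereocentre. The enamine geometry is erased on aromatisation, and the transient stereocentres (C3 of a 3H-indole, sulfur of a sulfoxide) disappear.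

Key step: step 4

Remark: the N-aryl enamine made in step 3 is drawn as the Z isomer, held by an N–H···N hydrogen bond to the pyrimidine. It is assumed to equilibrate with the E isomer and the imine tautomer, so its geometry does not affect the cyclisation.

**Route**

Step 1
Reactants: 1 3,4-dibromoaniline
Product: 2 4,5-dibromo-2-iodoaniline
Conditions: NIS (1.05 equiv), AcOH, rt, exclusion of light
Reagents that add atoms: N-iodosuccinimide, C1CC(=O)N(I)C1=O
Why: Electrophilic aromatic iodination of an aniline, in which the para position is blocked by bromine and the ortho position between NH2 and Br is shielded, so iodine should enter the free ortho carbon and stop at mono-iodination because the product is deactivated.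

Step 2
Reactants: 3 4-methyl-2-(methylthio)pyrimidine; 4 N,N-dimethylformamide dimethyl acetal
Product: 5 4-[(E)-2-(dimethylamino)vinyl]-2-(methylthio)pyrimidine
Conditions: neat 4 (3 equiv), 110 °C, MeOH distilled off
Reagents that add atoms: none
Why: Condensation of a C–H acidic azine methyl group with an amide acetal (the enamine-forming stage of a Leimgruber–Batcho-type sequence), in which the carbanion of the 4-methyl group adds to the methoxyiminium ion and loss of methanol gives the conjugated E enamine under thermodynamic control.

Step 3
Reactants: 2 4,5-dibromo-2-iodoaniline; 5 4-[(E)-2-(dimethylamino)vinyl]-2-(methylthio)pyrimidine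
Product: 6 (Z)-N-(4,5-dibromo-2-iodophenyl)-2-[2-(methylthio)pyrimidin-4-yl]ethen-1-amine
Conditions: AcOH, 80 °C
Reagents that add atoms: none
Why: Acid-promoted enamine exchange (transamination) of a push–pull enamine, in which protonation at the β-carbon gives a vinylogous amidinium ion, the arylamine adds at the α-carbon and dimethylamine leaves and is held as its acetate, so the equilibrium should run to the conjugated N-aryl enamine.

Step 4
Reactants: 6 (Z)-N-(4,5-dibromo-2-iodophenyl)-2-[2-(methylthio)pyrimidin-4-yl]ethen-1-amine
Product: 8 5,6-dibromo-3-[2-(methylthio)pyrimidin-4-yl]-1H-indole, via 3H-indole tautomer 7 (not isolated)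
Conditions: Pd(OAc)2 (5 mol %), DABCO (3 equiv), degassed DMF, 85 °C
Reagents that add atoms: none
Why: Zerovalent palladium formed in situ from Pd(OAc)2 should insert into the C–I bond of 6, after which the enamine β-carbon, the only carbon nucleophile in the molecule, attacks the divalent arylpalladium iodide to give a six-membered palladacycle; reductive elimination forges C3–C3a, DABCO takes up HI, and the 3H-indole 7 tautomerises to the aromatic indole 8. The closest known reaction type is the intramolecular Heck-type arylation of N-(2-iodoaryl) enaminones, enamino esters and aldehyde-derived enamines that delivers 3-substituted indoles. The pyrrole ring is the only ring closed, formally in a 5-endo-trig mode at C3–C3a, which the palladacycle pathway makes feasible. No stereocentre is created, and the Z or E geometry of the enamine is immaterial because the isomers interconvert through the imine tautomer. The step needs oxidative addition at C–I in preference to the two C–Br bonds, which the weaker C–I bond, the phosphine-free catalyst, the moderate temperature and the fast intramolecular capture should secure. The site of the iodine, ortho to nitrogen and para to one bromine, fixes the 5,6-dibromo pattern of the indole.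

Step 5
Reactants: 8 5,6-dibromo-3-[2-(methylthio)pyrimidin-4-yl]-1H-indole
Product: 10 5,6-dibromo-3-[2-(methylsulfonyl)pyrimidin-4-yl]-1H-indole, via sulfoxide 9 (not isolated)
Conditions: mCPBA (2.3 equiv), CH2Cl2/THF, 0 °C to rt
Reagents that add atoms: meta-chloroperoxybenzoic acid, OOC(=O)c1cccc(Cl)c1
Why: Peracid oxidation of a thioether through the sulfoxide to the sulfone, in which sulfur is the most nucleophilic site, the indole is deactivated by its two bromines and by conjugation of its nitrogen lone pair into the pyrimidine, and any remaining sulfoxide 9 is also a competent leaving group in the next step.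

Step 6
Reactants: 10 5,6-dibromo-3-[2-(methylsulfonyl)pyrimidin-4-yl]-1H-indole
Product: 11 meridianin F, 4-(5,6-dibromo-1H-indol-3-yl)pyrimidin-2-amine
Conditions: NH3 (0.5 M in 1,4-dioxane, excess), sealed tube, 80 °C
Reagents that add atoms: ammonia, N
Why: Nucleophilic aromatic substitution (SNAr, addition–elimination) at pyrimidine C2', which is flanked by both ring nitrogens and bears methanesulfinate as leaving group, whereas the unactivated aryl bromides of the benzo ring should be inert to ammonia.

**Compound list**

1 | 3,4-dibromoaniline | Nc1ccc(Br)c(Br)c1 | starting material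
2 | 4,5-dibromo-2-iodoaniline | Nc1cc(Br)c(Br)cc1I | intermediate
3 | 4-methyl-2-(methylthio)pyrimidine | Cc1ccnc(SC)n1 | starting material
4 | N,N-dimethylformamide dimethyl acetal | COC(OC)N(C)C | starting material
5 | 4-[(E)-2-(dimethylamino)vinyl]-2-(methylthio)pyrimidine | CN(C)/C=C/c1ccnc(SC)n1 | intermediate
6 | (Z)-N-(4,5-dibromo-2-iodophenyl)-2-[2-(methylthio)pyrimidin-4-yl]ethen-1-amine | CSc1nccc(/C=C\Nc2cc(Br)c(Br)cc2I)n1 | intermediate
7 | 5,6-dibromo-3-[2-(methylthio)pyrimidin-4-yl]-3H-indole (racemic at C3; formed in the flask, not isolated) | CSc1nccc(C2C=Nc3cc(Br)c(Br)cc32)n1 | intermediate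
8 | 5,6-dibromo-3-[2-(methylthio)pyrimidin-4-yl]-1H-indole | CSc1nccc(-c2c[nH]c3cc(Br)c(Br)cc23)n1 | intermediate
9 | 5,6-dibromo-3-[2-(methylsulfinyl)pyrimidin-4-yl]-1H-indole (racemic at sulfur; formed in the flask, not isolated) | CS(=O)c1nccc(-c2c[nH]c3cc(Br)c(Br)cc23)n1 | intermediate
10 | 5,6-dibromo-3-[2-(methylsulfonyl)pyrimidin-4-yl]-1H-indole | CS(=O)(=O)c1nccc(-c2c[nH]c3cc(Br)c(Br)cc23)n1 | intermediate
11 | meridianin F, 4-(5,6-dibromo-1H-indol-3-yl)pyrimidin-2-amine | Nc1nccc(-c2c[nH]c3cc(Br)c(Br)cc23)n1 | target

**Step count**

Total: 6 steps. Longest linear sequence: 5 steps (step 1 or step 2, then steps 3 to 6).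

**Steps most likely to fail**

1. Step 4. The deprotonated vinylogous amidine may bind palladium as an N,N-chelate, or the thioether may bind it, so that the 5-endo closure becomes slow. Forcing the reaction would then bring insertion into the C–Br bonds, with oligomerisation or loss of bromine. The fallback sets out from 2 and comes back at 8. Commercial 4-chloro-2-(methylthio)pyrimidine and ethynyltrimethylsilane would be joined by Sonogashira coupling (PdCl2(PPh3)2, CuI, Et3N, THF) to give 2-(methylthio)-4-[(trimethylsilyl)ethynyl]pyrimidine F1. Larock heteroannulation of 2 with F1 (Pd(OAc)2, K2CO3, LiCl, DMF, 100 °C) would close the same pyrrole ring by alkyne carbopalladation instead of enamine attack. The silyl group should end up next to nitrogen, giving 5,6-dibromo-3-[2-(methylthio)pyrimidin-4-yl]-2-(trimethylsilyl)-1H-indole F2. Protodesilylation with Bu4NF in wet THF would then give 8.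

2. Step 3. The ortho-iodinated, doubly brominated arylamine is weakly nucleophilic, so the exchange may stall. The protonated enamine may then hydrolyse, or the aniline may be acetylated in hot acetic acid. The fallback sets out from 5 and comes back at 6. Hydrolysis of 5 with dilute aqueous HCl in THF should give [2-(methylthio)pyrimidin-4-yl]acetaldehyde F3, expected to rest largely as its hydrogen-bonded enol. Condensation of F3 with 2 in toluene with catalytic TsOH and azeotropic removal of water would give 6. The reaction is then driven by irreversible loss of water and no longer depends on an amine-exchange equilibrium.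

3. Step 5. The peracid may attack the indole C2=C3 bond or a pyrimidine nitrogen, and poor solubility of the NH indole may leave the oxidation incomplete. The fallback sets out from 8 and comes back at 11 without any oxidant. Acid hydrolysis of the thioether (6 M HCl, AcOH, reflux) should give 4-(5,6-dibromo-1H-indol-3-yl)pyrimidin-2(1H)-one F4. Deoxychlorination with POCl3 at reflux would give 5,6-dibromo-3-(2-chloropyrimidin-4-yl)-1H-indole F5. Displacement of chloride with NH3 in 1,4-dioxane in a sealed tube would give 11.

**Further compounds**

F1 | step 4 | 2-(methylthio)-4-[(trimethylsilyl)ethynyl]pyrimidine | CSc1nccc(C#C[Si](C)(C)C)n1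
F2 | step 4 | 5,6-dibromo-3-[2-(methylthio)pyrimidin-4-yl]-2-(trimethylsilyl)-1H-indole | CSc1nccc(-c2c([Si](C)(C)C)[nH]c3cc(Br)c(Br)cc23)n1
F3 | step 3 | [2-(methylthio)pyrimidin-4-yl]acetaldehyde | CSc1nccc(CC=O)n1
F4 | step 5 | 4-(5,6-dibromo-1H-indol-3-yl)pyrimidin-2(1H)-one | O=c1nc(-c2c[nH]c3cc(Br)c(Br)cc23)cc[nH]1
F5 | step 5 | 5,6-dibromo-3-(2-chloropyrimidin-4-yl)-1H-indole | Clc1nccc(-c2c[nH]c3cc(Br)c(Br)cc23)n1
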